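**Plan**

1. Numbering follows the bicyclo[7.2.0]undecane core: C1/C9 ring-fusion CH, C10 the cyclobutane CH2, C11 the quaternary carbon, C8 the methylidene carbon, C4/C5 the epoxide, C12–C16 the side chain (C12 = C=O, C15 = carbinol, C16 = CH2OAc).
2. Late cuts: the epoxide O (from the E-C4=C5 olefin), C16–OAc (acetate opening of a C15/C16 epoxide), C13=C14 (aldol condensation of a C12 methyl ketone with (S)-2-methylglycidal), C8=CH2 (Wittig).
3. Ring cut: C4–C8. The nine-membered ring is the Grob ring-expansion product of a 6-5 hydrindanediol monomesylate, itself built on a cyclohexanone by aldol (C4–C5), methylation (C4–CH3) and samarium Barbier closure (C7–C8).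
4. Key cut: C9–C10 and C1–C11 together. C9 is α and C1 is β to C8, whose methylidene is a masked ketone, and C10 is a bare CH2 beside quaternary C11. The four-membered ring is therefore the head-to-tail [2+2] photoadduct of cyclohex-2-enone (ring C8, C9, C1, C2, C3, C4) and a 1,1-disubstituted alkene.
5. Forward order: cyclobutane on a six-membered ring, cyclopentanol annulation, fragmentation to the nine-membered ring, methylenation, side chain, epoxide.
6. Stereochemistry: C1 from a chiral Lewis acid in the photocycloaddition; C11 from exo placement of the bulky masked-acetyl group; C9 thermodynamically (cis at the 6-4 stage, trans at the 9-4 stage, so both photo-isomers and all C4/C5 diastereomers converge); E-olefin from the stereospecific Grob; C4/C5 epoxide by peripheral attack as in caryophyllene; C15 from (R)-2-methylglycidol.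

Key step: step 3

Remark 1: the sense of induction of the AlBr3-activated oxazaborolidine is taken by analogy with the cyclohexenone/isobutene case; should it prove opposite, the enantiomeric prolinol-derived catalyst is used.
Remark 2: the (S) configuration at C12 is arbitrary, since this centre is oxidised away in step 12; one enantiomer is used so that each intermediate is a single compound and C12 can act as an internal resolving centre.

**Route**

Step 1
Reactants: 1 3-methylbut-3-en-2-one
Product: 2 (2S)-3-methylbut-3-en-2-ol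
Conditions: (R)-Me-CBS (10 mol%), catecholborane, toluene, −78 °C
Reagents that add atoms: none
Why: Corey–Bakshi–Shibata reduction, in which the catalyst-bound enone is reduced 1,2 with the isopropenyl group as the large substituent, which should set the (S) carbinol centre (C12).

Step 2
Reactants: 2 (2S)-3-methylbut-3-en-2-ol
Product: 3 triisopropyl{[(2S)-3-methylbut-3-en-2-yl]oxy}silane
Conditions: TIPSOTf, 2,6-lutidine, CH2Cl2, 0 °C
Reagents that add atoms: triisopropylsilyl trifluoromethanesulfonate, CC(C)[Si](C(C)C)(C(C)C)OS(=O)(=O)C(F)(F)F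
Why: Standard silylation of a secondary alcohol with a silyl triflate and a hindered base, giving the bulky and weakly Lewis-basic ether that step 3 needs.

Step 3
Reactants: 3 triisopropyl{[(2S)-3-methylbut-3-en-2-yl]oxy}silane; 4 cyclohex-2-en-1-one
Product: 6 (1R,6R,7R)-7-methyl-7-[(1S)-1-(triisopropylsilyloxy)ethyl]bicyclo[4.2.0]octan-2-one (cis-fused), via trans-fused photoadduct 5 (not isolated)
Conditions: prolinol-derived oxazaborolidine·AlBr3 (50 mol%), 3 (5 equiv, excess recovered), hν (366 nm), CH2Cl2, −75 °C; then basic Al2O3, CH2Cl2, rt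
Reagents that add atoms: none
Why: Excitation of the Lewis-acid-bound enone and intersystem crossing give a triplet that bonds C9 to the CH2 terminus (C10) of the alkene, and the resulting 1,4-biradical (tertiary radical at C11, secondary radical at C1) closes the C1–C11 bond after spin inversion. The closest known reaction type is the chiral oxazaborolidine–AlBr3-catalysed intermolecular [2+2] photocycloaddition of cyclohex-2-enone with 1,1-disubstituted alkenes (racemic forerunner: cyclohexenone plus isobutene). The only ring closed is the cyclobutane, by stepwise [2π+2π] addition ending in 1,4-biradical recombination, head-to-tail, so that the quaternary carbon lands on the enone β-carbon. C1 is set by the catalyst, which covers one face of the bound enone; C11 is set by the closing biradical placing the bulky 1-(silyloxy)ethyl group exo (cis to H1) and the methyl towards C2; C9 is not controlled in the photoreaction, and the trans-fused adduct 5 is funnelled into cis-fused 6 by enolisation on basic alumina (its final trans configuration is set in step 9). The step needs head-to-tail regioselectivity (secured by the non-conjugated alkyl-type 1,1-disubstituted alkene), face selectivity (catalyst) and exo/endo selectivity at C11 (size difference CH3 versus CH(OTIPS)CH3); the TIPS ether is chosen because it is too hindered to compete with the enone for the Lewis acid.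

Step 4
Reactants: 6 (1R,6R,7R)-7-methyl-7-[(1S)-1-(triisopropylsilyloxy)ethyl]bicyclo[4.2.0]octan-2-one; 7 3-[(tert-butyldimethylsilyl)oxy]propanal
Product: 8 (1R,3S,6R,7R)-3-[(1S)-3-(tert-butyldimethylsilyloxy)-1-hydroxypropyl]-7-methyl-7-[(1S)-1-(triisopropylsilyloxy)ethyl]bicyclo[4.2.0]octan-2-one
Conditions: LDA, THF, −78 °C; then 7, −78 °C; AcOH quench
Reagents that add atoms: none
Why: Kinetic deprotonation should occur at the α′-CH2 (C4) and not at the ring-fusion C9–H, and the lithium enolate adds to the aldehyde from the convex face through a Zimmerman–Traxler chair (aldol addition, anti adduct expected), which sets C5, while the C4 centre is planarised again in step 5.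

Step 5
Reactants: 8 (1R,3S,6R,7R)-3-[(1S)-3-(tert-butyldimethylsilyloxy)-1-hydroxypropyl]-7-methyl-7-[(1S)-1-(triisopropylsilyloxy)ethyl]bicyclo[4.2.0]octan-2-one
Product: 9 (1R,3R,6R,7R)-3-[(1S)-3-(tert-butyldimethylsilyloxy)-1-hydroxypropyl]-3,7-dimethyl-7-[(1S)-1-(triisopropylsilyloxy)ethyl]bicyclo[4.2.0]octan-2-one
Conditions: LDA (2.3 equiv), THF, −78 → −40 °C; MeI, DMPU, −78 → −20 °C; AcOH quench
Reagents that add atoms: iodomethane, CI
Why: Fráter–Seebach-type alkylation of the chelated alkoxide–enolate dianion, in which iodomethane attacks C4 anti to the C6 chain on C5 and so creates the quaternary C4 with CH3 and O5 in the relationship (cis on the later cyclopentane) that step 9 translates into the E olefin.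

Step 6
Reactants: 9 (1R,3R,6R,7R)-3-[(1S)-3-(tert-butyldimethylsilyloxy)-1-hydroxypropyl]-3,7-dimethyl-7-[(1S)-1-(triisopropylsilyloxy)ethyl]bicyclo[4.2.0]octan-2-one
Product: 10 (1R,3R,6R,7R)-3-[(1S)-1,3-dihydroxypropyl]-3,7-dimethyl-7-[(1S)-1-(triisopropylsilyloxy)ethyl]bicyclo[4.2.0]octan-2-one
Conditions: HF·pyridine, pyridine, THF, 0 °C
Reagents that add atoms: none
Why: Buffered HF·pyridine should cleave the unhindered primary TBS ether selectively (silyl ether cleavage), the neopentylic secondary TIPS ether being far slower.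

Step 7
Reactants: 10 (1R,3R,6R,7R)-3-[(1S)-1,3-dihydroxypropyl]-3,7-dimethyl-7-[(1S)-1-(triisopropylsilyloxy)ethyl]bicyclo[4.2.0]octan-2-one
Product: 11 (1R,3R,6R,7R)-3-[(1S)-1-hydroxy-3-iodopropyl]-3,7-dimethyl-7-[(1S)-1-(triisopropylsilyloxy)ethyl]bicyclo[4.2.0]octan-2-one
Conditions: I2, PPh3, imidazole, CH2Cl2, 0 °C
Reagents that add atoms: iodine, II
Why: Appel-type (Garegg–Samuelsson) iodination converts the primary alcohol into the iodide, the neopentylic secondary C5–OH being too hindered for SN2 displacement.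

Step 8
Reactants: 11 (1R,3R,6R,7R)-3-[(1S)-1-hydroxy-3-iodopropyl]-3,7-dimethyl-7-[(1S)-1-(triisopropylsilyloxy)ethyl]bicyclo[4.2.0]octan-2-one
Product: 12 tricyclic diol (cis-fused hydrindane-1,3-diol on the cis-fused cyclobutane of 6; tertiary C8–OH; secondary C5–OH cis to the C4 methyl and to C8–OH)
Conditions: SmI2, HMPA, THF, −78 → 0 °C
Reagents that add atoms: none
Why: Samarium Barbier cyclisation, in which the primary alkylsamarium (or radical) adds 5-exo to the C8 ketone and the short tether should force the cis-fused hydrindanol, setting C8 with OH cis to the C4 methyl.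

Step 9
Reactants: 12 tricyclic diol
Product: 15 (1R,4E,9S,11R)-4,11-dimethyl-11-[(1S)-1-(triisopropylsilyloxy)ethyl]bicyclo[7.2.0]undec-4-en-8-one (trans-fused), via hydrindanol mesylate 13 (not isolated), via cis-fused cyclononenone 14 (not isolated)
Conditions: MsCl, Et3N, CH2Cl2, −10 °C; concentrate; then KOtBu, t-BuOH/THF, 0 °C → rt
Reagents that add atoms: none
Why: Sulfene mesylation should take only the secondary C5–OH, and the tertiary C8 alkoxide then triggers a Grob fragmentation in which the C4–C8 bond anti-periplanar to C5–OMs breaks to give the C8 ketone and, stereospecifically, the E-C4=C5 olefin (OMs cis to CH3), after which tert-butoxide epimerises C9 through the enolate to the more stable trans-fused bicyclo[7.2.0] ketone.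

Step 10
Reactants: 15 (1R,4E,9S,11R)-4,11-dimethyl-11-[(1S)-1-(triisopropylsilyloxy)ethyl]bicyclo[7.2.0]undec-4-en-8-one
Product: 16 (1R,4E,9S,11R)-4,11-dimethyl-8-methylidene-11-[(1S)-1-(triisopropylsilyloxy)ethyl]bicyclo[7.2.0]undec-4-ene
Conditions: Ph3PCH3Br, KOtBu, THF, 0 → 40 °C
Reagents that add atoms: methyltriphenylphosphonium bromide, C[P+](c1ccccc1)(c1ccccc1)c1ccccc1.[Br-]
Why: Wittig methylenation of the hindered ketone with the non-stabilised ylide, C9 being already in its thermodynamic (trans) configuration so that the basic medium should not change it.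

Step 11
Reactants: 16 (1R,4E,9S,11R)-4,11-dimethyl-8-methylidene-11-[(1S)-1-(triisopropylsilyloxy)ethyl]bicyclo[7.2.0]undec-4-ene
Product: 17 (1S)-1-[(1R,4E,9S,11R)-4,11-dimethyl-8-methylidenebicyclo[7.2.0]undec-4-en-11-yl]ethan-1-ol
Conditions: TBAF, THF, 50 °C
Reagents that add atoms: none
Why: Fluoride-mediated cleavage of the TIPS ether (desilylation) under non-acidic conditions that leave the acid-sensitive 1,5-diene untouched.

Step 12
Reactants: 17 (1S)-1-[(1R,4E,9S,11R)-4,11-dimethyl-8-methylidenebicyclo[7.2.0]undec-4-en-11-yl]ethan-1-ol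
Product: 18 1-[(1R,4E,9S,11R)-4,11-dimethyl-8-methylidenebicyclo[7.2.0]undec-4-en-11-yl]ethan-1-one
Conditions: Dess–Martin periodinane, NaHCO3, CH2Cl2, 0 °C → rt
Reagents that add atoms: none
Why: Dess–Martin oxidation of the secondary alcohol gives the methyl ketone under buffered conditions and erases the auxiliary C12 centre.

Step 13
Reactants: 19 [(2R)-2-methyloxiran-2-yl]methanol
Product: 20 (2S)-2-methyloxirane-2-carbaldehyde
Conditions: Dess–Martin periodinane, NaHCO3, CH2Cl2, 0 °C (used as a solution)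
Reagents that add atoms: none
Why: Dess–Martin oxidation of the epoxy alcohol gives the non-enolisable epoxy aldehyde without touching the epoxide, the quaternary centre (later C15) being carried over unchanged.

Step 14
Reactants: 18 1-[(1R,4E,9S,11R)-4,11-dimethyl-8-methylidenebicyclo[7.2.0]undec-4-en-11-yl]ethan-1-one; 20 (2S)-2-methyloxirane-2-carbaldehyde
Product: 23 (2E)-1-[(1R,4E,9S,11R)-4,11-dimethyl-8-methylidenebicyclo[7.2.0]undec-4-en-11-yl]-3-[(2R)-2-methyloxiran-2-yl]prop-2-en-1-one, via aldol adduct 21 (not isolated), via aldol mesylate 22 (not isolated)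
Conditions: LDA, THF, −78 °C; 20, −78 °C; MsCl, −78 → 0 °C; DBU, rt
Reagents that add atoms: none
Why: Directed aldol addition of the kinetic lithium enolate of the methyl ketone (only its CH3 side is enolisable) to the non-enolisable aldehyde, O-mesylation of the aldolate in situ and E1cB elimination with DBU should give the thermodynamically favoured E-enone (aldol condensation), C15 being untouched.

Step 15
Reactants: 23 (2E)-1-[(1R,4E,9S,11R)-4,11-dimethyl-8-methylidenebicyclo[7.2.0]undec-4-en-11-yl]-3-[(2R)-2-methyloxiran-2-yl]prop-2-en-1-one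
Product: 24 (2R,3E)-5-[(1R,4E,9S,11R)-4,11-dimethyl-8-methylidenebicyclo[7.2.0]undec-4-en-11-yl]-2-hydroxy-2-methyl-5-oxopent-3-en-1-yl acetate
Conditions: CsOAc, AcOH, DMF, 60 °C
Reagents that add atoms: acetic acid, CC(=O)O
Why: SN2 opening of the 2,2-disubstituted epoxide by acetate at its unhindered CH2 terminus (carboxylate epoxide opening) should give the tertiary alcohol and primary acetate with C15 unchanged, ionisation at the tertiary allylic carbon being disfavoured by the enone.

Step 16
Reactants: 24 (2R,3E)-5-[(1R,4E,9S,11R)-4,11-dimethyl-8-methylidenebicyclo[7.2.0]undec-4-en-11-yl]-2-hydroxy-2-methyl-5-oxopent-3-en-1-yl acetate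
Product: 25 target CNP0186939.2
Conditions: mCPBA (1.05 equiv), NaHCO3, CH2Cl2, 0 °C
Reagents that add atoms: 3-chloroperbenzoic acid, OOC(=O)c1cccc(Cl)c1
Why: Prilezhaev epoxidation, in which the strained electron-rich E-trisubstituted ring olefin should react much faster than the methylidene group or the enone, and the peracid attacks its exposed outer face in the preferred ring conformers as in the caryophyllene to caryophyllene oxide case, which sets C4 and C5.

**Compound list**

1 | 3-methylbut-3-en-2-one | CC(=O)C(C)=C | starting material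
2 | (2S)-3-methylbut-3-en-2-ol | C=C(C)[C@H](C)O | intermediate
3 | triisopropyl{[(2S)-3-methylbut-3-en-2-yl]oxy}silane | C=C(C)[C@H](C)O[Si](C(C)C)(C(C)C)C(C)C | intermediate
4 | cyclohex-2-en-1-one | O=C1C=CCCC1 | starting material
5 | (1S,6R,7R)-7-methyl-7-[(1S)-1-(triisopropylsilyloxy)ethyl]bicyclo[4.2.0]octan-2-one (trans-fused; not isolated) | O=C1CCC[C@@H]2[C@@H]1C[C@@]2(C)[C@H](C)O[Si](C(C)C)(C(C)C)C(C)C | intermediate
6 | (1R,6R,7R)-7-methyl-7-[(1S)-1-(triisopropylsilyloxy)ethyl]bicyclo[4.2.0]octan-2-one (cis-fused) | O=C1CCC[C@@H]2[C@H]1C[C@@]2(C)[C@H](C)O[Si](C(C)C)(C(C)C)C(C)C | intermediate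
7 | 3-[(tert-butyldimethylsilyl)oxy]propanal | O=CCCO[Si](C)(C)C(C)(C)C | starting material
8 | (1R,3S,6R,7R)-3-[(1S)-3-(tert-butyldimethylsilyloxy)-1-hydroxypropyl]-7-methyl-7-[(1S)-1-(triisopropylsilyloxy)ethyl]bicyclo[4.2.0]octan-2-one | O=C1[C@H]([C@@H](O)CCO[Si](C)(C)C(C)(C)C)CC[C@@H]2[C@H]1C[C@@]2(C)[C@H](C)O[Si](C(C)C)(C(C)C)C(C)C | intermediate
9 | (1R,3R,6R,7R)-3-[(1S)-3-(tert-butyldimethylsilyloxy)-1-hydroxypropyl]-3,7-dimethyl-7-[(1S)-1-(triisopropylsilyloxy)ethyl]bicyclo[4.2.0]octan-2-one | O=C1[C@@](C)([C@@H](O)CCO[Si](C)(C)C(C)(C)C)CC[C@@H]2[C@H]1C[C@@]2(C)[C@H](C)O[Si](C(C)C)(C(C)C)C(C)C | intermediate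
10 | (1R,3R,6R,7R)-3-[(1S)-1,3-dihydroxypropyl]-3,7-dimethyl-7-[(1S)-1-(triisopropylsilyloxy)ethyl]bicyclo[4.2.0]octan-2-one | O=C1[C@@](C)([C@@H](O)CCO)CC[C@@H]2[C@H]1C[C@@]2(C)[C@H](C)O[Si](C(C)C)(C(C)C)C(C)C | intermediate
11 | (1R,3R,6R,7R)-3-[(1S)-1-hydroxy-3-iodopropyl]-3,7-dimethyl-7-[(1S)-1-(triisopropylsilyloxy)ethyl]bicyclo[4.2.0]octan-2-one | O=C1[C@@](C)([C@@H](O)CCI)CC[C@@H]2[C@H]1C[C@@]2(C)[C@H](C)O[Si](C(C)C)(C(C)C)C(C)C | intermediate
12 | tricyclic diol: cis-fused hydrindane-1,3-diol on the cis-fused cyclobutane; tertiary C8–OH, secondary C5–OH and C4 methyl all on one face of the cyclopentane | O[C@]12CC[C@H](O)[C@@]1(C)CC[C@@H]3[C@H]2C[C@@]3(C)[C@H](C)O[Si](C(C)C)(C(C)C)C(C)C | intermediate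
13 | C5 methanesulfonate of 12 (not isolated) | O[C@]12CC[C@H](OS(C)(=O)=O)[C@@]1(C)CC[C@@H]3[C@H]2C[C@@]3(C)[C@H](C)O[Si](C(C)C)(C(C)C)C(C)C | intermediate
14 | (1R,4E,9R,11R)-4,11-dimethyl-11-[(1S)-1-(triisopropylsilyloxy)ethyl]bicyclo[7.2.0]undec-4-en-8-one (cis-fused; not isolated) | O=C1CC/C=C(\C)CC[C@@H]2[C@H]1C[C@@]2(C)[C@H](C)O[Si](C(C)C)(C(C)C)C(C)C | intermediate
15 | (1R,4E,9S,11R)-4,11-dimethyl-11-[(1S)-1-(triisopropylsilyloxy)ethyl]bicyclo[7.2.0]undec-4-en-8-one (trans-fused) | O=C1CC/C=C(\C)CC[C@@H]2[C@@H]1C[C@@]2(C)[C@H](C)O[Si](C(C)C)(C(C)C)C(C)C | intermediate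
16 | (1R,4E,9S,11R)-4,11-dimethyl-8-methylidene-11-[(1S)-1-(triisopropylsilyloxy)ethyl]bicyclo[7.2.0]undec-4-ene | C=C1CC/C=C(\C)CC[C@@H]2[C@@H]1C[C@@]2(C)[C@H](C)O[Si](C(C)C)(C(C)C)C(C)C | intermediate
17 | (1S)-1-[(1R,4E,9S,11R)-4,11-dimethyl-8-methylidenebicyclo[7.2.0]undec-4-en-11-yl]ethan-1-ol | C=C1CC/C=C(\C)CC[C@@H]2[C@@H]1C[C@@]2(C)[C@H](C)O | intermediate
18 | 1-[(1R,4E,9S,11R)-4,11-dimethyl-8-methylidenebicyclo[7.2.0]undec-4-en-11-yl]ethan-1-one | C=C1CC/C=C(\C)CC[C@@H]2[C@@H]1C[C@@]2(C)C(C)=O | intermediate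
19 | [(2R)-2-methyloxiran-2-yl]methanol | OC[C@@]1(C)OC1 | starting material
20 | (2S)-2-methyloxirane-2-carbaldehyde | O=C[C@@]1(C)OC1 | intermediate
21 | aldol adduct of 18 and 20: β-hydroxy ketone, both C14 epimers (formed as the lithium alkoxide; not isolated) | C=C1CC/C=C(\C)CC[C@@H]2[C@@H]1C[C@@]2(C)C(=O)CC(O)[C@@]1(C)OC1 | intermediate
22 | C14 methanesulfonate of 21 (not isolated) | C=C1CC/C=C(\C)CC[C@@H]2[C@@H]1C[C@@]2(C)C(=O)CC(OS(C)(=O)=O)[C@@]1(C)OC1 | intermediate
23 | (2E)-1-[(1R,4E,9S,11R)-4,11-dimethyl-8-methylidenebicyclo[7.2.0]undec-4-en-11-yl]-3-[(2R)-2-methyloxiran-2-yl]prop-2-en-1-one | C=C1CC/C=C(\C)CC[C@@H]2[C@@H]1C[C@@]2(C)C(=O)/C=C/[C@@]1(C)OC1 | intermediate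
24 | (2R,3E)-5-[(1R,4E,9S,11R)-4,11-dimethyl-8-methylidenebicyclo[7.2.0]undec-4-en-11-yl]-2-hydroxy-2-methyl-5-oxopent-3-en-1-yl acetate | C=C1CC/C=C(\C)CC[C@@H]2[C@@H]1C[C@@]2(C)C(=O)/C=C/[C@@](C)(O)COC(C)=O | intermediate
25 | CNP0186939.2: (2R,3E)-5-[(1R,4R,6R,10S,12R)-4,12-dimethyl-9-methylidene-5-oxatricyclo[8.2.0.0(4,6)]dodecan-12-yl]-2-hydroxy-2-methyl-5-oxopent-3-en-1-yl acetate | C=C1CC[C@H]2O[C@]2(C)CC[C@@H]2[C@@H]1C[C@@]2(C)C(=O)/C=C/[C@@](C)(O)COC(C)=O | target

**Totals and risks**

Total step count: 16. Longest linear sequence: 15 steps (steps 1–12 and 14–16); step 13 is a one-step side branch.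

Steps most likely to fail:

1. Step 3. Process at risk: loss of catalyst control (binding or ionisation of the allylic silyl ether by the Lewis acid, or an uncatalysed background addition), giving poor face selectivity; the exo/endo discrimination at C11 may also be only moderate. Fallback: starting again from 3 and 4, the photocycloaddition is run without Lewis acid (350 nm, excess 3, CH2Cl2, then basic alumina), as in the classical cyclohexenone/isobutene addition. Both antipodal cores then form, but because C12 is homochiral they are diastereomers: 6 and the core-antipodal cis-fused adduct F1. These are separated by chromatography, and the route is rejoined at 6.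

2. Step 5. Process at risk: deprotonation at the ring-fusion carbon C9 instead of C4, or retro-aldol cleavage of the dianion. Fallback, which secures regiochemistry by double activation instead of chelation: from 8, Dess–Martin oxidation gives the 1,3-diketone F2. K2CO3/MeI in acetone C-methylates the doubly activated C4 from the convex face to give the methylated diketone F3. Chelation-controlled reduction (Zn(BH4)2, Et2O, −30 °C) of the less hindered side-chain ketone then gives 9. Any C5-epimeric alcohol F4 is separated and recycled to F3 by reoxidation. The route is rejoined at 9.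

3. Step 14. Process at risk: rearrangement or opening of the epoxide by the neighbouring lithium alkoxide (Payne-type) before mesylation, and incomplete elimination. Fallback, an olefination in place of the aldol condensation: from 18, LDA then diethyl chlorophosphate gives the enol phosphate F5. A second treatment with LDA induces the 1,3-phosphorus shift to the β-ketophosphonate F6. A Masamune–Roush Horner–Wadsworth–Emmons reaction of F6 with 20 (LiCl, i-Pr2NEt, MeCN) gives the E-enone, and the route is rejoined at 23.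

**Further compounds**

F1 | step 3 | (1S,6S,7S)-7-methyl-7-[(1S)-1-(triisopropylsilyloxy)ethyl]bicyclo[4.2.0]octan-2-one | O=C1CCC[C@H]2[C@@H]1C[C@]2(C)[C@H](C)O[Si](C(C)C)(C(C)C)C(C)C
F2 | step 5 | 3-[3-(tert-butyldimethylsilyloxy)propanoyl] derivative of 6 (1,3-diketone; C3 labile) | O=C1C(C(=O)CCO[Si](C)(C)C(C)(C)C)CC[C@@H]2[C@H]1C[C@@]2(C)[C@H](C)O[Si](C(C)C)(C(C)C)C(C)C
F3 | step 5 | (1R,3R,6R,7R)-3-[3-(tert-butyldimethylsilyloxy)propanoyl]-3,7-dimethyl-7-[(1S)-1-(triisopropylsilyloxy)ethyl]bicyclo[4.2.0]octan-2-one | O=C1[C@@](C)(C(=O)CCO[Si](C)(C)C(C)(C)C)CC[C@@H]2[C@H]1C[C@@]2(C)[C@H](C)O[Si](C(C)C)(C(C)C)C(C)C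
F4 | step 5 | C5 epimer of 9: (1R,3R,6R,7R)-3-[(1R)-3-(tert-butyldimethylsilyloxy)-1-hydroxypropyl]-3,7-dimethyl-7-[(1S)-1-(triisopropylsilyloxy)ethyl]bicyclo[4.2.0]octan-2-one | O=C1[C@@](C)([C@H](O)CCO[Si](C)(C)C(C)(C)C)CC[C@@H]2[C@H]1C[C@@]2(C)[C@H](C)O[Si](C(C)C)(C(C)C)C(C)C
F5 | step 14 | diethyl 1-[(1R,4E,9S,11R)-4,11-dimethyl-8-methylidenebicyclo[7.2.0]undec-4-en-11-yl]ethenyl phosphate | C=C1CC/C=C(\C)CC[C@@H]2[C@@H]1C[C@@]2(C)C(=C)OP(=O)(OCC)OCC
F6 | step 14 | diethyl {2-[(1R,4E,9S,11R)-4,11-dimethyl-8-methylidenebicyclo[7.2.0]undec-4-en-11-yl]-2-oxoethyl}phosphonate | C=C1CC/C=C(\C)CC[C@@H]2[C@@H]1C[C@@]2(C)C(=O)CP(=O)(OCC)OCC
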